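## Analysis of the target

Kazinol H is a flavan: benzene ring A is fused to the dihydropyran ring C, ring B sits on C2, and a 2,2-dimethyl-2H-pyran (ring D) is fused to ring B across C3'–C4' with its oxygen on C4'. Ring A carries a free hydroxyl at C7 and a 1,1-dimethylallyl group at C6, whose first carbon is quaternary. Ring B is pentasubstituted: C1' (bond to C2), a prenyl group at C2', ring D at C3'/C4' and a free hydroxyl at C5'. The only stereocentre is C2 (S); it is a benzylic ether carbon with no neighbouring stereocentre or carbonyl group to direct it.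

The molecule holds three kinds of alkene (a trisubstituted prenyl alkene, a terminal vinyl group and the styrene-type alkene of ring D), so hydrogenation, peracids and strong electrophiles are excluded once these are present. Both phenols are electron-rich, acid would add the C7 hydroxyl to its neighbouring vinyl group, and the C2–O1 bond can ionise with help from the para oxygen O4'. The difficulty is to set C2 without a C4 carbonyl that would have to be removed again, next to a crowded ring B, and to build the quaternary carbon on ring A. The strategy rests on one feature: C2 is bonded to both O1 and C1', and O4' is para to C1'. A metal on C2 is therefore a stabilised benzyl species that the ring A phenol can attack.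

## Retrosynthetic reasoning

**24 to 23.** The last bond cut is O5'–Si. The ring B phenol, next to the ring D oxygen, is the most oxidisable site and stays masked through the oxidative palladium step and the hot rearrangement. Fluoride removes the silyl group without touching alkenes or C2.

**23 to 21 (through 22).** The C6–C(quaternary) bond is cut, which returns the 1,1-dimethylallyl group to O7 as a prenyl ether. A [3,3] shift builds the quaternary carbon without reagent and inverts the allyl unit exactly as needed. It also keeps the terminal vinyl group out of the palladium step and protects O7 during it. The forward reaction must choose C6 over C8. C6 is para to O1 and unhindered, whereas C8 lies between two oxygens.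

**21 to 7 and 20.** Both bonds from C2 to its non-hydrogen partners outside the chain, C2–C1' and O1–C2, are cut. This divides the molecule into two halves of similar size, each derived from a benzaldehyde, and the stereocentre is created in the convergent step. The forward reaction has to deliver the aryl group of 20 to the terminal alkene carbon of 7, bring palladium back onto that carbon, and let the phenol close ring C under control of a chiral ligand.

**7 to 5 (through 6), then 4, 3, 1 and 2.** The C3–C4 bond is cut. A vinyl nucleophile adds to the ortho-quinone methide 6 released from 5. The positions of allyl group, hydroxyl and prenyl ether are fixed by aldehyde 1, whose hydrogen-bonded 2-hydroxyl leaves only the 4-hydroxyl free for alkylation by 2. No palladium is used on this branch, which matters because the aryl prenyl ether can be ionised by low-valent palladium.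

**20 to 19, 18 and 17.** The C1'–B bond is traced back to a C1'–O bond through the pinacol boronate and the triflate. Boron comes last on ring B because an arylboron compound would not survive the oxidation that creates the C1' oxygen.

**17 to 16.** The C2'–CH2 bond of the prenyl group is cut at the bromine that has marked C2' since the starting material. No regiochemical question arises on the ring.

**16 to 14 (through 15).** Ring D is opened to a tertiary propargyl ether on O4'. The forward cascade (Claisen shift, hydrogen shift, oxa-6π closure) can reach only C3', because the other ortho position, C5', carries the silyloxy group.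

**14 to 12 (through 13).** The C1'–O bond comes from the formyl carbon by a Baeyer–Villiger oxidation. This is placed while the only unsaturation is a terminal alkyne. Later, a peracid would attack the prenyl and ring D alkenes, and the aldehyde has no free ortho or para hydroxyl for the alkaline hydrogen peroxide variant.

**12 to 11, 9 and 10, then 8.** The formyl group para to the future O4' makes that hydroxyl of catechol 9 the more acidic one, so it is etherified selectively with 10. The remaining hydroxyl is then silylated. The formyl group thus serves twice: it differentiates the two oxygens and later becomes the C1' oxygen. Demethylation of 8 comes first, when nothing acid-sensitive is present.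

## Alternatives that were turned down

**Alternative 1:** The cuts are C6–C(quaternary) on ring A and the C3'–C and O–C bonds of ring D, so that both return to aryl ethers in the flavan bis-ether A1 (7-O-prenyl, 4'-O-(1,1-dimethylpropargyl)). Heating A1 would run both rearrangements in one flask and give the 5'-triisopropylsilyl ether A2.
- For: no reagent is needed, the quaternary carbon and ring D form together, and ring D can only form at C3'. On late-stage economy this is stronger than the chosen route.
- Against: it does not address C2 or ring C, so A1 still needs an enantioselective flavan synthesis. The two neighbouring oxygens of ring B would have to be differentiated without the para-formyl group that does this in 9. The two shifts have different thermal demands, so the ortho-(1,1-dimethylallyl)phenol formed first must endure the harsher heating needed by the propargyl ether.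
- Comparison: the chosen route uses the same ring A shift alone and builds ring D on a small benzaldehyde. What it offers in place of the one-flask finish is that the convergent step itself creates C2.

**Alternative 2:** The cut is O1–C8a. The S alcohol A3, with a bromine on the ring A carbon that becomes C8a, would be cyclised by palladium-catalysed aryl ether formation to the bis-silyl ether A4.
- For: every reaction type is established. The configuration comes from an asymmetric ketone reduction and is retained, because no bond to C2 is made or broken. On certainty of stereocontrol this is stronger than the chosen route.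
- Against: a secondary benzylic alkoxide on palladium can lose a β-hydrogen, which gives the ketone and the debrominated arene. The bromide is electron-rich and adds slowly. The arylpalladium meets the terminal vinyl group, which must already be in place. A3 is a long linear construct (brominated ring A with the quaternary carbon, a three-carbon link, ketone, reduction) with two silyl groups.
- Comparison: the chosen route gives up that certainty for convergence and a shorter sequence.

**Alternative 3:** The cuts are O1–C2 and C3–C4. A chiral phosphoric acid would dehydrate the 2-hydroxybenzyl alcohol A5 to its ortho-quinone methide, which would add the ring B styrene A6 to give the bis-silyl ether A7.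
- For: it is as convergent as the chosen route, forms two bonds and ring C, has inherent regiochemistry and needs no metal. Ring A already carries the 1,1-dimethylallyl group, so no late rearrangement is needed; on that point it is stronger.
- Against: a Brønsted acid meets an acid-sensitive para-alkoxystyrene, the ring D alkene and the prenyl groups. An unsubstituted quinone methide self-condenses readily. The catalyst binds the quinone methide oxygen, whereas the new stereocentre arises on a styrene carbon without a hydrogen-bonding handle, most likely in the closure of a benzylic cation. The C2–O1 bond of A7 can re-ionise under the same acid.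
- Comparison: the chosen route places the chiral ligand on the metal bound to C2 when the C–O bond forms and works without acid. It shares the risk of ionisation assisted by O4'.

Key step: step 14

Assumption: the sense of induction of the pyridine-oxazoline ligand in step 14 cannot be predicted with confidence; the ligand enantiomer that favours the S flavan is to be chosen by trial.

## Route

Step 1
Reactants: 1 2,4-dihydroxybenzaldehyde; 2 1-bromo-3-methylbut-2-ene
Product: 3 2-hydroxy-4-[(3-methylbut-2-en-1-yl)oxy]benzaldehyde
Conditions: K2CO3 (1.1 equiv), acetone, 40 °C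
Reagents that add atoms: none
Why: Williamson ether synthesis; the 2-hydroxyl is held in a hydrogen bond to the formyl group and is the less reactive one, so alkylation should occur at the 4-hydroxyl.

Step 2
Reactants: 3 2-hydroxy-4-[(3-methylbut-2-en-1-yl)oxy]benzaldehyde
Product: 4 tert-butyl 2-formyl-5-[(3-methylbut-2-en-1-yl)oxy]phenyl carbonate
Conditions: Boc2O, DMAP (cat.), i-Pr2NEt, THF, 0 °C to rt
Reagents that add atoms: di-tert-butyl dicarbonate, CC(C)(C)OC(=O)OC(=O)OC(C)(C)C
Why: DMAP-catalysed O-acylation of the phenol; the aryl carbonate later supplies the leaving group for anionic generation of the ortho-quinone methide.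

Step 3
Reactants: 4 tert-butyl 2-formyl-5-[(3-methylbut-2-en-1-yl)oxy]phenyl carbonate
Product: 5 tert-butyl 2-(hydroxymethyl)-5-[(3-methylbut-2-en-1-yl)oxy]phenyl carbonate
Conditions: NaBH4, THF–MeOH, −20 °C; aq NH4Cl
Reagents that add atoms: none
Why: Chemoselective hydride reduction of the aldehyde; low temperature and a protic quench should keep the benzylic alkoxide from attacking the neighbouring carbonate, which would start the quinone methide cascade too early.

Step 4
Reactants: 5 tert-butyl 2-(hydroxymethyl)-5-[(3-methylbut-2-en-1-yl)oxy]phenyl carbonate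
Product: 7 2-allyl-5-[(3-methylbut-2-en-1-yl)oxy]phenol, via ortho-quinone methide 6 (not isolated)
Conditions: vinylmagnesium bromide (3 equiv), THF, −78 °C to rt; aq NH4Cl
Reagents that add atoms: vinylmagnesium bromide, C=C[Mg]Br
Why: Anionic ortho-quinone methide generation followed by 1,4-addition: the magnesium alkoxide takes over the carbonate group, the phenoxide expels tert-butyl carbonate to give 6, and a second equivalent of the Grignard reagent adds to the exocyclic methylene carbon. This forms the C3–C4 bond and restores the free phenol; the aryl prenyl ether is inert to Grignard reagents.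

Step 5
Reactants: 8 2-bromo-4,5-dimethoxybenzaldehyde
Product: 9 2-bromo-4,5-dihydroxybenzaldehyde
Conditions: BBr3 (3 equiv), CH2Cl2, −78 °C to rt; H2O
Reagents that add atoms: none
Why: Lewis-acid cleavage of both aryl methyl ethers; aldehyde and aryl bromide tolerate BBr3, and no acid-sensitive group is present yet.

Step 6
Reactants: 9 2-bromo-4,5-dihydroxybenzaldehyde; 10 3-chloro-3-methylbut-1-yne
Product: 11 2-bromo-5-hydroxy-4-[(2-methylbut-3-yn-2-yl)oxy]benzaldehyde
Conditions: DBU (1.05 equiv), CuCl2·2H2O (1 mol %), MeCN, 0 °C, under argon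
Reagents that add atoms: none
Why: Copper-catalysed O-alkylation of a phenoxide with a tertiary propargylic chloride; one equivalent of base should deprotonate the hydroxyl para to the formyl group, by far the more acidic one, so the ether forms on the future O4'. The low temperature keeps the free neighbouring hydroxyl from adding to the alkyne.

Step 7
Reactants: 11 2-bromo-5-hydroxy-4-[(2-methylbut-3-yn-2-yl)oxy]benzaldehyde
Product: 12 2-bromo-5-[(tert-butyldimethylsilyl)oxy]-4-[(2-methylbut-3-yn-2-yl)oxy]benzaldehyde
Conditions: TBSCl, imidazole, DMF, 0 °C to rt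
Reagents that add atoms: tert-butyldimethylsilyl chloride, CC(C)(C)[Si](C)(C)Cl
Why: Standard silylation of the remaining phenol; it comes before any heating and blocks C5', so that the later rearrangement can only reach C3'.

Step 8
Reactants: 12 2-bromo-5-[(tert-butyldimethylsilyl)oxy]-4-[(2-methylbut-3-yn-2-yl)oxy]benzaldehyde
Product: 14 2-bromo-5-[(tert-butyldimethylsilyl)oxy]-4-[(2-methylbut-3-yn-2-yl)oxy]phenol, via aryl formate 13 (not isolated)
Conditions: mCPBA, CH2Cl2, 0 °C to rt; then Et3N, MeOH, 0 °C
Reagents that add atoms: 3-chloroperoxybenzoic acid, O=C(OO)c1cccc(Cl)c1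
Why: Baeyer–Villiger oxidation of an electron-rich benzaldehyde (Dakin-type outcome): the aryl group, activated by the para ether oxygen, migrates to give formate 13, which mild methanolysis cleaves. The terminal alkyne is inert to the peracid, which is why the oxidation is placed before any alkene exists.

Step 9
Reactants: 14 2-bromo-5-[(tert-butyldimethylsilyl)oxy]-4-[(2-methylbut-3-yn-2-yl)oxy]phenol
Product: 16 5-bromo-8-[(tert-butyldimethylsilyl)oxy]-2,2-dimethyl-2H-chromen-6-ol, via allenyl hydroquinone 15 (not isolated)
Conditions: N,N-diethylaniline, 170 °C, under argon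
Reagents that add atoms: none
Why: Aromatic propargyl Claisen rearrangement to the only free ortho position gives 15 after tautomerisation; a 1,5-hydrogen shift to an ortho-quinone methide and oxa-6π electrocyclisation then close ring D.

Step 10
Reactants: 16 5-bromo-8-[(tert-butyldimethylsilyl)oxy]-2,2-dimethyl-2H-chromen-6-ol
Product: 17 8-[(tert-butyldimethylsilyl)oxy]-2,2-dimethyl-5-(3-methylbut-2-en-1-yl)-2H-chromen-6-ol
Conditions: tributyl(3-methylbut-2-en-1-yl)stannane, Pd(PPh3)4 (10 mol %), DMF, 100 °C
Reagents that add atoms: tributyl(3-methylbut-2-en-1-yl)stannane, CC(C)=CC[Sn](CCCC)(CCCC)CCCC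
Why: Stille coupling under neutral conditions, which tolerates the free phenol and the aryl silyl ether; reductive elimination at the less substituted allyl terminus should give the linear prenyl group at the carbon marked by bromine.

Step 11
Reactants: 17 8-[(tert-butyldimethylsilyl)oxy]-2,2-dimethyl-5-(3-methylbut-2-en-1-yl)-2H-chromen-6-ol
Product: 18 8-[(tert-butyldimethylsilyl)oxy]-2,2-dimethyl-5-(3-methylbut-2-en-1-yl)-2H-chromen-6-yl trifluoromethanesulfonate
Conditions: PhNTf2, Et3N, DMAP (cat.), CH2Cl2, rt
Reagents that add atoms: N-phenylbis(trifluoromethanesulfonimide), O=S(=O)(N(c1ccccc1)S(=O)(=O)C(F)(F)F)C(F)(F)F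
Why: Sulfonylation of the phenol with a mild triflating agent that releases no strong acid, so the ortho-prenyl phenol is not cyclised and the alkenes are untouched.

Step 12
Reactants: 18 8-[(tert-butyldimethylsilyl)oxy]-2,2-dimethyl-5-(3-methylbut-2-en-1-yl)-2H-chromen-6-yl trifluoromethanesulfonate
Product: 19 tert-butyl{[2,2-dimethyl-5-(3-methylbut-2-en-1-yl)-6-(4,4,5,5-tetramethyl-1,3,2-dioxaborolan-2-yl)-2H-chromen-8-yl]oxy}dimethylsilane
Conditions: bis(pinacolato)diboron, PdCl2(dppf) (5 mol %), KOAc, 1,4-dioxane, 90 °C
Reagents that add atoms: bis(pinacolato)diboron, CC1(C)OB(OC1(C)C)B1OC(C)(C)C(C)(C)O1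
Why: Miyaura borylation of an aryl triflate with only one ortho substituent; the weak acetate base does not promote coupling of the product with unreacted triflate.

Step 13
Reactants: 19 tert-butyl{[2,2-dimethyl-5-(3-methylbut-2-en-1-yl)-6-(4,4,5,5-tetramethyl-1,3,2-dioxaborolan-2-yl)-2H-chromen-8-yl]oxy}dimethylsilane
Product: 20 {8-[(tert-butyldimethylsilyl)oxy]-2,2-dimethyl-5-(3-methylbut-2-en-1-yl)-2H-chromen-6-yl}boronic acid
Conditions: NaIO4, NH4OAc, acetone–H2O, rt
Reagents that add atoms: water, O
Why: Oxidative cleavage of a pinacol boronate: hydrolysis is driven by periodate cleavage of the released pinacol; periodate alone does not attack alkenes or the silyl ether.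

Step 14
Reactants: 7 2-allyl-5-[(3-methylbut-2-en-1-yl)oxy]phenol; 20 {8-[(tert-butyldimethylsilyl)oxy]-2,2-dimethyl-5-(3-methylbut-2-en-1-yl)-2H-chromen-6-yl}boronic acid
Product: 21 (2S)-2-{8-[(tert-butyldimethylsilyl)oxy]-2,2-dimethyl-5-(3-methylbut-2-en-1-yl)-2H-chromen-6-yl}-7-[(3-methylbut-2-en-1-yl)oxy]-3,4-dihydro-2H-chromene
Conditions: Pd(OAc)2 (10 mol %), 4-tert-butyl-2-[5-(trifluoromethyl)pyridin-2-yl]-4,5-dihydrooxazole (15 mol %, enantiomer found to give (2S)-21), 1,4-benzoquinone (1.5 equiv), N,N-dimethylacetamide, 40 °C, 7 (1.5 equiv) added slowly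
Reagents that add atoms: none
Why: Proposed new method: transmetalation of 20 to the ligated divalent palladium gives an arylpalladium species that inserts the allyl alkene of 7 with the aryl group on the terminal carbon (future C2) and the metal on C3; β-hydride elimination towards C2 and re-insertion without release of the styrene move palladium to C2, where the η3-benzyl form is stabilised by O4' para to C1', and the ring A phenoxide attacks this carbon, forming O1–C2 and releasing zerovalent palladium for reoxidation by 1,4-benzoquinone. The closest known reaction types are the oxidative 1,1-difunctionalisations of terminal alkenes by divalent palladium (1,1-arylacetoxylation, 1,1-arylfluorination, 1,1-diarylation), which pass through the same stabilised benzylic palladium, and palladium carboetherification of alkenyl phenols; what is new is a tethered phenol as the second partner. Ring C closes by carbon–oxygen bond formation, a six-membered attack of O1 on the benzylic carbon C2 of the η3-benzylpalladium. The C2 stereocentre is set by the chiral pyridine-oxazoline ligand, which decides the face of the benzylic carbon that the phenoxide reaches (or, if the walk is not reversible, the alkene face to which the palladium hydride re-adds). Regiochemistry needs aryl delivery to the unhindered terminal carbon and capture only at C2: palladium on C3 is an unstabilised secondary alkyl that should lose a β-hydrogen faster than it forms a carbon–oxygen bond, and palladium on C4 cannot close a ring with O1. Chemoselectivity rests on the monosubstituted alkene of 7 inserting much faster than the trisubstituted prenyl alkenes and the hindered ring D alkene, and the 1,1-dimethylallyl vinyl group is deliberately absent at this stage. Slow addition of 7 keeps arylpalladium ahead of direct oxypalladation of the allylphenol.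

Step 15
Reactants: 21 (2S)-2-{8-[(tert-butyldimethylsilyl)oxy]-2,2-dimethyl-5-(3-methylbut-2-en-1-yl)-2H-chromen-6-yl}-7-[(3-methylbut-2-en-1-yl)oxy]-3,4-dihydro-2H-chromene
Product: 23 (2S)-2-{8-[(tert-butyldimethylsilyl)oxy]-2,2-dimethyl-5-(3-methylbut-2-en-1-yl)-2H-chromen-6-yl}-6-(2-methylbut-3-en-2-yl)-3,4-dihydro-2H-chromen-7-ol, via ortho-dienone 22 (not isolated)
Conditions: N,N-diethylaniline, 190 °C, sealed tube, under argon
Reagents that add atoms: none
Why: Aromatic Claisen rearrangement of the aryl prenyl ether: the [3,3] shift gives dienone 22 with the quaternary carbon on C6, and tautomerisation restores the phenol. C6 is expected over C8 because it is para to O1 and unhindered, whereas C8 lies between O1 and O7; C2 takes no part and should keep its configuration.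

Step 16
Reactants: 23 (2S)-2-{8-[(tert-butyldimethylsilyl)oxy]-2,2-dimethyl-5-(3-methylbut-2-en-1-yl)-2H-chromen-6-yl}-6-(2-methylbut-3-en-2-yl)-3,4-dihydro-2H-chromen-7-ol
Product: 24 kazinol H, (2S)-2-[8-hydroxy-2,2-dimethyl-5-(3-methylbut-2-en-1-yl)-2H-chromen-6-yl]-6-(2-methylbut-3-en-2-yl)-3,4-dihydro-2H-chromen-7-ol
Conditions: TBAF, AcOH, THF, 0 °C
Reagents that add atoms: none
Why: Fluoride cleavage of the aryl silyl ether; buffering with acetic acid avoids free phenoxides of the two electron-rich rings, and neither the alkenes nor C2 are affected.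

## Compound list

1 | 2,4-dihydroxybenzaldehyde | O=Cc1ccc(O)cc1O | starting material
2 | 1-bromo-3-methylbut-2-ene | CC(C)=CCBr | starting material
3 | 2-hydroxy-4-[(3-methylbut-2-en-1-yl)oxy]benzaldehyde | O=Cc1ccc(OCC=C(C)C)cc1O | intermediate
4 | tert-butyl 2-formyl-5-[(3-methylbut-2-en-1-yl)oxy]phenyl carbonate | O=Cc1ccc(OCC=C(C)C)cc1OC(=O)OC(C)(C)C | intermediate
5 | tert-butyl 2-(hydroxymethyl)-5-[(3-methylbut-2-en-1-yl)oxy]phenyl carbonate | OCc1ccc(OCC=C(C)C)cc1OC(=O)OC(C)(C)C | intermediate
6 | 6-methylidene-3-[(3-methylbut-2-en-1-yl)oxy]cyclohexa-2,4-dien-1-one (ortho-quinone methide) | C=C1C=CC(OCC=C(C)C)=CC1=O | intermediate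
7 | 2-allyl-5-[(3-methylbut-2-en-1-yl)oxy]phenol | C=CCc1ccc(OCC=C(C)C)cc1O | intermediate
8 | 2-bromo-4,5-dimethoxybenzaldehyde | COc1cc(Br)c(C=O)cc1OC | starting material
9 | 2-bromo-4,5-dihydroxybenzaldehyde | O=Cc1cc(O)c(O)cc1Br | intermediate
10 | 3-chloro-3-methylbut-1-yne | C#CC(C)(C)Cl | starting material
11 | 2-bromo-5-hydroxy-4-[(2-methylbut-3-yn-2-yl)oxy]benzaldehyde | O=Cc1cc(O)c(OC(C)(C)C#C)cc1Br | intermediate
12 | 2-bromo-5-[(tert-butyldimethylsilyl)oxy]-4-[(2-methylbut-3-yn-2-yl)oxy]benzaldehyde | O=Cc1cc(O[Si](C)(C)C(C)(C)C)c(OC(C)(C)C#C)cc1Br | intermediate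
13 | 2-bromo-5-[(tert-butyldimethylsilyl)oxy]-4-[(2-methylbut-3-yn-2-yl)oxy]phenyl formate | O=COc1cc(O[Si](C)(C)C(C)(C)C)c(OC(C)(C)C#C)cc1Br | intermediate
14 | 2-bromo-5-[(tert-butyldimethylsilyl)oxy]-4-[(2-methylbut-3-yn-2-yl)oxy]phenol | Oc1cc(O[Si](C)(C)C(C)(C)C)c(OC(C)(C)C#C)cc1Br | intermediate
15 | 2-bromo-5-[(tert-butyldimethylsilyl)oxy]-3-(3-methylbuta-1,2-dien-1-yl)benzene-1,4-diol | Oc1cc(O[Si](C)(C)C(C)(C)C)c(O)c(C=C=C(C)C)c1Br | intermediate
16 | 5-bromo-8-[(tert-butyldimethylsilyl)oxy]-2,2-dimethyl-2H-chromen-6-ol | CC1(C)C=Cc2c(Br)c(O)cc(O[Si](C)(C)C(C)(C)C)c2O1 | intermediate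
17 | 8-[(tert-butyldimethylsilyl)oxy]-2,2-dimethyl-5-(3-methylbut-2-en-1-yl)-2H-chromen-6-ol | CC(C)=CCc1c(O)cc(O[Si](C)(C)C(C)(C)C)c2OC(C)(C)C=Cc12 | intermediate
18 | 8-[(tert-butyldimethylsilyl)oxy]-2,2-dimethyl-5-(3-methylbut-2-en-1-yl)-2H-chromen-6-yl trifluoromethanesulfonate | CC(C)=CCc1c(OS(=O)(=O)C(F)(F)F)cc(O[Si](C)(C)C(C)(C)C)c2OC(C)(C)C=Cc12 | intermediate
19 | tert-butyl{[2,2-dimethyl-5-(3-methylbut-2-en-1-yl)-6-(4,4,5,5-tetramethyl-1,3,2-dioxaborolan-2-yl)-2H-chromen-8-yl]oxy}dimethylsilane | CC(C)=CCc1c(B3OC(C)(C)C(C)(C)O3)cc(O[Si](C)(C)C(C)(C)C)c2OC(C)(C)C=Cc12 | intermediate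
20 | {8-[(tert-butyldimethylsilyl)oxy]-2,2-dimethyl-5-(3-methylbut-2-en-1-yl)-2H-chromen-6-yl}boronic acid | OB(O)c1cc(O[Si](C)(C)C(C)(C)C)c2c(c1CC=C(C)C)C=CC(C)(C)O2 | intermediate
21 | (2S)-2-{8-[(tert-butyldimethylsilyl)oxy]-2,2-dimethyl-5-(3-methylbut-2-en-1-yl)-2H-chromen-6-yl}-7-[(3-methylbut-2-en-1-yl)oxy]-3,4-dihydro-2H-chromene | CC(C)=CCOc1ccc2c(c1)O[C@H](c1cc(O[Si](C)(C)C(C)(C)C)c3c(c1CC=C(C)C)C=CC(C)(C)O3)CC2 | intermediate
22 | (2S)-2-{8-[(tert-butyldimethylsilyl)oxy]-2,2-dimethyl-5-(3-methylbut-2-en-1-yl)-2H-chromen-6-yl}-6-(2-methylbut-3-en-2-yl)-3,4-dihydro-2H-chromen-7(6H)-one (ortho-dienone, C6 epimers) | O=C1C=C2O[C@H](c3cc(O[Si](C)(C)C(C)(C)C)c4c(c3CC=C(C)C)C=CC(C)(C)O4)CCC2=CC1C(C)(C)C=C | intermediate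
23 | (2S)-2-{8-[(tert-butyldimethylsilyl)oxy]-2,2-dimethyl-5-(3-methylbut-2-en-1-yl)-2H-chromen-6-yl}-6-(2-methylbut-3-en-2-yl)-3,4-dihydro-2H-chromen-7-ol | C=CC(C)(C)c1cc2c(cc1O)O[C@H](c1cc(O[Si](C)(C)C(C)(C)C)c3c(c1CC=C(C)C)C=CC(C)(C)O3)CC2 | intermediate
24 | kazinol H, (2S)-2-[8-hydroxy-2,2-dimethyl-5-(3-methylbut-2-en-1-yl)-2H-chromen-6-yl]-6-(2-methylbut-3-en-2-yl)-3,4-dihydro-2H-chromen-7-ol | C=CC(C)(C)c1cc2c(cc1O)O[C@H](c1cc(O)c3c(c1CC=C(C)C)C=CC(C)(C)O3)CC2 | target

## Step count and least certain steps

Total step count: 16. Longest linear sequence: 12 steps (steps 5 to 16, from 8); the ring A branch (steps 1 to 4) joins at step 14.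

**Step 14 (key step, carries the label for a new method).** Several processes can divert it:
- oxypalladation of the allylphenol before aryl transfer (Wacker-type cyclisation);
- release of the alkene from the palladium hydride before re-insertion (plain oxidative Heck coupling);
- walk of palladium towards C4, where the metal can be lost through an ortho-quinone methide of ring A;
- ionisation of the C2–palladium bond with help from O4', so that ring closure escapes the ligand and enantiomeric purity erodes;
- cleavage of the prenyl ether by transient zerovalent palladium;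
- protodeboronation or homocoupling of the hindered boronic acid.

Fallback by known chemistry, from 18 and 5 back to 21. Stille coupling of 18 with tributyl(1-ethoxyvinyl)stannane (Pd(PPh3)4, LiCl, 1,4-dioxane) would give the 1-ethoxyvinyl arene F1, and dilute HCl in THF would hydrolyse it to the methyl ketone F2. The lithium enolate of F2 (from LiN(SiMe3)2) would be added to quinone methide 6, generated from 5 with tert-butylmagnesium chloride as in step 4, to give the saturated ketone F3. Asymmetric transfer hydrogenation with RuCl[(R,R)-TsDPEN](p-cymene) in formic acid–triethylamine should reduce only the ketone and give the R alcohol F4. An intramolecular Mitsunobu reaction (PPh3, diisopropyl azodicarboxylate, THF) then closes O1–C2 with inversion and returns to 21.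

**Step 15.** The heat needed for the shift can also drive further reaction of the product phenol: addition of the new hydroxyl to the neighbouring vinyl group, rearrangement of the 1,1-dimethylallyl group, and loss of the prenyl unit. Attack at C8 is a smaller risk. Fallback from 21: the rearrangement is run with acetic anhydride and NaOAc in N,N-diethylaniline, so that the phenol is acetylated as it forms. This gives the 7-O-acetate F5, which cannot react further; brief methanolysis (K2CO3, MeOH, 0 °C) returns to 23.

**Step 10.** Oxidative addition into an electron-rich bromide with two ortho substituents may be slow, and allyl transposition during coupling would place the substituted terminus on the ring. Fallback from 16: Stille coupling with allyltributylstannane (Pd(PPh3)4, DMF), which has no such ambiguity, would give the 5-allyl chromenol F6. Cross-metathesis with 2-methylbut-2-ene and the second-generation Grubbs catalyst RuCl2(=CHPh)(PCy3)(H2IMes) then converts allyl into prenyl and returns to 17; the ring D alkene, next to a quaternary carbon, should not take part.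

**Step 6.** Site selection between the two catechol hydroxyls may be incomplete, double alkylation may occur, or the copper salt may oxidise the catechol. Fallback from 9: silylation of both hydroxyls (TBSCl, imidazole) gives the bis-silyl ether F7. Mild base (Cs2CO3, DMF–H2O) removes the silyl group para to the formyl group, the better leaving phenoxide, and gives the 4-hydroxy-5-silyloxy aldehyde F8. Any silyl migration favours this same isomer. Alkylation of F8 with 10 under the conditions of step 6 returns to 12.

**Step 4 (with step 3).** The carbonate may migrate to the benzylic oxygen already during reduction, the Grignard reagent may attack the carbonate carbonyl, or the quinone methide may oligomerise. Fallback from 3: silylation (TBSCl, imidazole) gives the silyl ether aldehyde F9, and NaBH4 reduces it to the benzyl alcohol F10. CBr4 and PPh3 (Appel reaction) convert F10 into the benzyl bromide F11. Vinylmagnesium bromide with CuI (10 mol %) in THF at −30 °C displaces the bromide to give the allyl arene silyl ether F12, and TBAF returns to 7.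

## Further compounds

F1 | step 14 | tert-butyl{[6-(1-ethoxyethenyl)-2,2-dimethyl-5-(3-methylbut-2-en-1-yl)-2H-chromen-8-yl]oxy}dimethylsilane | C=C(OCC)c1cc(O[Si](C)(C)C(C)(C)C)c2c(c1CC=C(C)C)C=CC(C)(C)O2
F2 | step 14 | 1-{8-[(tert-butyldimethylsilyl)oxy]-2,2-dimethyl-5-(3-methylbut-2-en-1-yl)-2H-chromen-6-yl}ethan-1-one | CC(=O)c1cc(O[Si](C)(C)C(C)(C)C)c2c(c1CC=C(C)C)C=CC(C)(C)O2
F3 | step 14 | 1-{8-[(tert-butyldimethylsilyl)oxy]-2,2-dimethyl-5-(3-methylbut-2-en-1-yl)-2H-chromen-6-yl}-3-{2-hydroxy-4-[(3-methylbut-2-en-1-yl)oxy]phenyl}propan-1-one | O=C(CCc1ccc(OCC=C(C)C)cc1O)c1cc(O[Si](C)(C)C(C)(C)C)c2c(c1CC=C(C)C)C=CC(C)(C)O2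
F4 | step 14 | (1R)-1-{8-[(tert-butyldimethylsilyl)oxy]-2,2-dimethyl-5-(3-methylbut-2-en-1-yl)-2H-chromen-6-yl}-3-{2-hydroxy-4-[(3-methylbut-2-en-1-yl)oxy]phenyl}propan-1-ol | O[C@H](CCc1ccc(OCC=C(C)C)cc1O)c1cc(O[Si](C)(C)C(C)(C)C)c2c(c1CC=C(C)C)C=CC(C)(C)O2
F5 | step 15 | (2S)-2-{8-[(tert-butyldimethylsilyl)oxy]-2,2-dimethyl-5-(3-methylbut-2-en-1-yl)-2H-chromen-6-yl}-6-(2-methylbut-3-en-2-yl)-3,4-dihydro-2H-chromen-7-yl acetate | C=CC(C)(C)c1cc2c(cc1OC(C)=O)O[C@H](c1cc(O[Si](C)(C)C(C)(C)C)c3c(c1CC=C(C)C)C=CC(C)(C)O3)CC2
F6 | step 10 | 5-allyl-8-[(tert-butyldimethylsilyl)oxy]-2,2-dimethyl-2H-chromen-6-ol | C=CCc1c(O)cc(O[Si](C)(C)C(C)(C)C)c2OC(C)(C)C=Cc12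
F7 | step 6 | 2-bromo-4,5-bis[(tert-butyldimethylsilyl)oxy]benzaldehyde | O=Cc1cc(O[Si](C)(C)C(C)(C)C)c(O[Si](C)(C)C(C)(C)C)cc1Br
F8 | step 6 | 2-bromo-5-[(tert-butyldimethylsilyl)oxy]-4-hydroxybenzaldehyde | O=Cc1cc(O[Si](C)(C)C(C)(C)C)c(O)cc1Br
F9 | step 4 | 2-[(tert-butyldimethylsilyl)oxy]-4-[(3-methylbut-2-en-1-yl)oxy]benzaldehyde | O=Cc1ccc(OCC=C(C)C)cc1O[Si](C)(C)C(C)(C)C
F10 | step 4 | {2-[(tert-butyldimethylsilyl)oxy]-4-[(3-methylbut-2-en-1-yl)oxy]phenyl}methanol | OCc1ccc(OCC=C(C)C)cc1O[Si](C)(C)C(C)(C)C
F11 | step 4 | {2-(bromomethyl)-5-[(3-methylbut-2-en-1-yl)oxy]phenoxy}(tert-butyl)dimethylsilane | BrCc1ccc(OCC=C(C)C)cc1O[Si](C)(C)C(C)(C)C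
F12 | step 4 | {2-allyl-5-[(3-methylbut-2-en-1-yl)oxy]phenoxy}(tert-butyl)dimethylsilane | C=CCc1ccc(OCC=C(C)C)cc1O[Si](C)(C)C(C)(C)C
A1 | alternative 1 | (2S)-7-[(3-methylbut-2-en-1-yl)oxy]-2-{2-(3-methylbut-2-en-1-yl)-4-[(2-methylbut-3-yn-2-yl)oxy]-5-[(triisopropylsilyl)oxy]phenyl}-3,4-dihydro-2H-chromene | CC(C)=CCOc1ccc2c(c1)O[C@H](c1cc(O[Si](C(C)C)(C(C)C)C(C)C)c(OC(C)(C)C#C)cc1CC=C(C)C)CC2
A2 | alternative 1 | (S)-kazinol H 5'-triisopropylsilyl ether | C=CC(C)(C)c1cc2c(cc1O)O[C@H](c1cc(O[Si](C(C)C)(C(C)C)C(C)C)c3c(c1CC=C(C)C)C=CC(C)(C)O3)CC2
A3 | alternative 2 | (1S)-3-{2-bromo-5-(2-methylbut-3-en-2-yl)-4-[(triisopropylsilyl)oxy]phenyl}-1-{2,2-dimethyl-5-(3-methylbut-2-en-1-yl)-8-[(triisopropylsilyl)oxy]-2H-chromen-6-yl}propan-1-ol | O[C@H](c1cc(O[Si](C(C)C)(C(C)C)C(C)C)c2c(c1CC=C(C)C)C=CC(C)(C)O2)CCc1cc(C(C)(C)C=C)c(O[Si](C(C)C)(C(C)C)C(C)C)cc1Br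
A4 | alternative 2 | (S)-kazinol H 7,5'-bis(triisopropylsilyl) ether | C=CC(C)(C)c1cc2c(cc1O[Si](C(C)C)(C(C)C)C(C)C)O[C@H](c1cc(O[Si](C(C)C)(C(C)C)C(C)C)c3c(c1CC=C(C)C)C=CC(C)(C)O3)CC2
A5 | alternative 3 | 5-[(tert-butyldimethylsilyl)oxy]-2-(hydroxymethyl)-4-(2-methylbut-3-en-2-yl)phenol | OCc1cc(C(C)(C)C=C)c(O[Si](C)(C)C(C)(C)C)cc1O
A6 | alternative 3 | tert-butyl{[6-ethenyl-2,2-dimethyl-5-(3-methylbut-2-en-1-yl)-2H-chromen-8-yl]oxy}dimethylsilane | C=Cc1cc(O[Si](C)(C)C(C)(C)C)c2c(c1CC=C(C)C)C=CC(C)(C)O2
A7 | alternative 3 | (S)-kazinol H 7,5'-bis(tert-butyldimethylsilyl) ether | C=CC(C)(C)c1cc2c(cc1O[Si](C)(C)C(C)(C)C)O[C@H](c1cc(O[Si](C)(C)C(C)(C)C)c3c(c1CC=C(C)C)C=CC(C)(C)O3)CC2
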